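**Plan**
- Retrosynthesis: the styryl end is cut at C3′=C4′ (phosphonate olefination). The cyclopentene is cut at C3a–C7a, C1–C2 and C2–C3 (alkyne + alkene + CO; the C2 oxygen is later removed with a hydrogen shift onto C3a). The acyclic dienyne is cut at C4–C5 ([3,3]) and at C5–C6 and C7–C7a (two Suzuki couplings).
- Enabling feature (indene numbering): C1, C2, C3 and the fusion bond C3a–C7a map onto an ethyl alkyne on C4 (C3, C3a), the distal C7a=C1 alkene of a (Z,E)-diene on C5, and one CO (C2). C3a carries only hydrogen, so it can be set after both rings exist.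
- Forward: a chiral propargylic alcohol becomes a (Z)-vinyl iodide and, by double coupling on a cis-diborylpropene, a trienyl carbinol. Its 2-methylhex-3-ynoate undergoes Ireland–Claisen rearrangement (C4–C5). One Pauson–Khand step closes the cyclohexene and the cyclopentenone together. Reduction, formate and Pd then move the alkene and set C3a; the side chain and the acid come last.
- Stereochemistry: the Noyori reduction is the only external source. The chair Ireland–Claisen relays it to C5 (alkene geometry) and C4 (ketene acetal geometry). The cyclisation sets C1 (E-alkene) and C7a (half-chair). Hydride anti to the C1 methyl sets C2–O, and palladium delivers hydrogen to C3a anti to the formate (trans ring fusion).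

Key step: step 13

Remark: indene numbering of the target (C1 CHMe, C2=C3 with Et on C3, C3a/C7a fusion, C4 Me/CO2H, C5 Et/dienyl, C6=C7 with Me on C7) is also used for the corresponding carbons of acyclic precursors; the sense of the Noyori reduction in step 3 is assigned by analogy with alk-1-yn-3-ones (alkyne as the unsaturated group), and the other catalyst enantiomer would be used if the α-silyloxy group inverted it.

**Route**

Step 1
Reactants: 1 but-1-yne; 2 (tert-butyldimethylsilyloxy)acetaldehyde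
Product: 4 rac-1-(tert-butyldimethylsilyloxy)hex-3-yn-2-ol, via but-1-yn-1-yllithium 3 (not isolated)
Conditions: n-BuLi, THF, −78 °C; then 2, −78 → 0 °C; H2O
Reagents that add atoms: none
Why: Deprotonation of the terminal alkyne and 1,2-addition of the lithium acetylide to the aldehyde is a standard acetylide addition; the carbinol is racemic here and is corrected in steps 2 and 3.

Step 2
Reactants: 4 rac-1-(tert-butyldimethylsilyloxy)hex-3-yn-2-ol
Product: 5 1-(tert-butyldimethylsilyloxy)hex-3-yn-2-one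
Conditions: activated MnO2, CH2Cl2, rt
Reagents that add atoms: none
Why: Manganese dioxide oxidises propargylic alcohols to ynones under neutral conditions that leave the silyl ether untouched.

Step 3
Reactants: 5 1-(tert-butyldimethylsilyloxy)hex-3-yn-2-one
Product: 6 (2S)-1-(tert-butyldimethylsilyloxy)hex-3-yn-2-ol
Conditions: RuCl[(R,R)-TsDPEN](p-cymene) (1 mol%), i-PrOH, rt
Reagents that add atoms: none
Why: Noyori asymmetric transfer hydrogenation of alkynyl ketones is highly enantioselective because the alkyne takes the place of the unsaturated group in the organised hydride-transfer transition state, and the (R,R)-catalyst should deliver hydride to the face that gives the (2S)-carbinol.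

Step 4
Reactants: 6 (2S)-1-(tert-butyldimethylsilyloxy)hex-3-yn-2-ol
Product: 8 (2S,3Z)-1-(tert-butyldimethylsilyloxy)-4-iodohex-3-en-2-ol, via cyclic alkenylalanate 7 (not isolated)
Conditions: Red-Al, THF, 0 °C; then I2, −78 °C
Reagents that add atoms: iodine, II
Why: Alkoxide-directed trans-hydroalumination of the propargylic alcohol puts hydride on C3 and aluminium on C4 within a five-membered alanate, and iodinolysis with retention gives the vinyl iodide with iodine cis to the carbinol carbon; the cold quench limits 1,2-silyl migration.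

Step 5
Reactants: 9 propyne; 10 bis(pinacolato)diboron
Product: 11 (E)-1,2-bis(4,4,5,5-tetramethyl-1,3,2-dioxaborolan-2-yl)prop-1-ene (the two boryl groups cis)
Conditions: Pt(PPh3)4 (3 mol%), DMF, 80 °C, sealed tube
Reagents that add atoms: none
Why: Platinum(0)-catalysed diboration adds both boryl groups to the same face of the alkyne, so the two later C–C bonds at C6 and C7 are fixed cis to each other.

Step 6
Reactants: 8 (2S,3Z)-1-(tert-butyldimethylsilyloxy)-4-iodohex-3-en-2-ol; 11 (E)-1,2-bis(4,4,5,5-tetramethyl-1,3,2-dioxaborolan-2-yl)prop-1-ene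
Product: 12 (2S,3Z,5E)-1-(tert-butyldimethylsilyloxy)-4-ethyl-6-(4,4,5,5-tetramethyl-1,3,2-dioxaborolan-2-yl)hepta-3,5-dien-2-ol
Conditions: PdCl2(dppf) (5 mol%), aq. K3PO4, THF, rt
Reagents that add atoms: none
Why: Suzuki–Miyaura coupling proceeds with retention at the iodide and selectively at the less hindered terminal C–B bond of a 1,2-diborylalkene, which forms C5–C6 and keeps the internal boronate for step 7.

Step 7
Reactants: 12 (2S,3Z,5E)-1-(tert-butyldimethylsilyloxy)-4-ethyl-6-(4,4,5,5-tetramethyl-1,3,2-dioxaborolan-2-yl)hepta-3,5-dien-2-ol; 13 (E)-1-bromoprop-1-ene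
Product: 14 (2S,3Z,5Z,7E)-1-(tert-butyldimethylsilyloxy)-4-ethyl-6-methylnona-3,5,7-trien-2-ol
Conditions: Pd(OAc)2/SPhos (5/10 mol%), K3PO4, THF–H2O, 40 °C
Reagents that add atoms: none
Why: A second Suzuki–Miyaura coupling with retention at both partners places the (E)-propenyl group cis to the C5 chain and completes the (Z)-C6=C7/(E)-C7a=C1 diene; the temperature is kept low because the cis-triene can electrocyclise.

Step 8
Reactants: 15 hex-3-yn-1-ol
Product: 16 hex-3-ynoic acid
Conditions: CrO3, H2SO4, acetone–H2O, 0 °C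
Reagents that add atoms: chromium trioxide, O=[Cr](=O)=O; water, O
Why: Jones oxidation takes the homopropargylic alcohol through the aldehyde hydrate to the 3-alkynoic acid, and the acidic medium does not isomerise the alkyne to the allene.

Step 9
Reactants: 16 hex-3-ynoic acid
Product: 18 rac-2-methylhex-3-ynoic acid, via dilithium enediolate 17 (not isolated)
Conditions: LDA (2.2 equiv), THF, −78 °C; MeI; aq. HCl
Reagents that add atoms: iodomethane, CI
Why: The carboxylic acid dianion is alkylated at the α-carbon at low temperature, which suppresses isomerisation to the allenic acid; the new centre is racemic and is planarised again in step 11.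

Step 10
Reactants: 14 (2S,3Z,5Z,7E)-1-(tert-butyldimethylsilyloxy)-4-ethyl-6-methylnona-3,5,7-trien-2-ol; 18 rac-2-methylhex-3-ynoic acid
Product: 19 (2S,3Z,5Z,7E)-1-(tert-butyldimethylsilyloxy)-4-ethyl-6-methylnona-3,5,7-trien-2-yl 2-methylhex-3-ynoate (both epimers at the acyl α-carbon)
Conditions: DCC, DMAP (5 mol%), CH2Cl2, −20 → 0 °C
Reagents that add atoms: none
Why: Steglich esterification acylates the secondary allylic alcohol with retention, and the low temperature with little DMAP keeps the 3-alkynoate from isomerising to the allenoate.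

Step 11
Reactants: 19 (2S,3Z,5Z,7E)-1-(tert-butyldimethylsilyloxy)-4-ethyl-6-methylnona-3,5,7-trien-2-yl 2-methylhex-3-ynoate
Product: 23 (2S,3S,4Z,6E)-2-(but-1-yn-1-yl)-3-[(1E)-3-(tert-butyldimethylsilyloxy)prop-1-en-1-yl]-3-ethyl-2,5-dimethylocta-4,6-dienoic acid, via lithium enolate 20 (not isolated), via silyl ketene acetal 21 (not isolated), via trimethylsilyl ester 22 (not isolated)
Conditions: TMSCl–Et3N, then LDA, THF, −78 °C; → rt → 40 °C; aq. citric acid
Reagents that add atoms: none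
Why: In this Ireland–Claisen rearrangement, kinetic enolisation in THF should place the larger methyl group cis to the allyloxy oxygen and the slim butynyl group cis to O–Li, and the silyl ketene acetal rearranges through a chair with CH2OTBS equatorial (enforced by allylic strain against the cis dienyl substituent), so the (2S)-carbinol and the (3Z)-alkene set C5, the ketene acetal geometry sets C4, and the new side-chain alkene is E.

Step 12
Reactants: 23 (2S,3S,4Z,6E)-2-(but-1-yn-1-yl)-3-[(1E)-3-(tert-butyldimethylsilyloxy)prop-1-en-1-yl]-3-ethyl-2,5-dimethylocta-4,6-dienoic acid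
Product: 24 methyl (2S,3S,4Z,6E)-2-(but-1-yn-1-yl)-3-[(1E)-3-(tert-butyldimethylsilyloxy)prop-1-en-1-yl]-3-ethyl-2,5-dimethylocta-4,6-dienoate
Conditions: MeI, K2CO3, DMF, rt
Reagents that add atoms: iodomethane, CI
Why: O-Alkylation of the carboxylate (SN2 at iodomethane) makes the ester without any attack at the carbonyl, which is shielded by two quaternary carbons.

Step 13
Reactants: 24 methyl (2S,3S,4Z,6E)-2-(but-1-yn-1-yl)-3-[(1E)-3-(tert-butyldimethylsilyloxy)prop-1-en-1-yl]-3-ethyl-2,5-dimethylocta-4,6-dienoate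
Product: 26 methyl (1S,4S,5S,7aR)-5-[(1E)-3-(tert-butyldimethylsilyloxy)prop-1-en-1-yl]-3,5-diethyl-1,4,7-trimethyl-2-oxo-2,4,5,7a-tetrahydro-1H-indene-4-carboxylate, via cobalt alkyne complex 25 (not isolated)
Conditions: Co2(CO)8 (1.1 equiv), ClCH2CH2Cl, rt; then n-BuSMe, 83 °C
Reagents that add atoms: dicobalt octacarbonyl (source of the C2 carbonyl), O=C=[Co](=C=O)(=C=O)(=C=O)[Co](=C=O)(=C=O)(=C=O)=C=O
Why: The butynyl group forms the μ-alkyne hexacarbonyldicobalt complex 25, thermal loss of CO (aided by the sulfide) lets the distal C7a=C1 alkene coordinate and insert into a Co–C bond to make C3a–C7a, and CO insertion (C1–C2) followed by reductive elimination (C2–C3) releases the enone; this is an intramolecular Pauson–Khand reaction of a 1,7-enyne whose two-carbon partner is the terminal double bond of a conjugated diene. The cyclohexene closes in the insertion step (6-exo with respect to the C7a=C1 bond) through the tether C4–C5–C6=C7, whose Z double bond already holds C5 and C7a cis, and the cyclopentenone closes on cobalt by the carbonylative union of C1, CO and C3. C1 is controlled by the E geometry of the C7a=C1 alkene, because insertion and carbonylation are suprafacial and leave the C1 methyl trans to C7; C7a is controlled relative to C4 and C5 by the half-chair of the forming ring, the conformer with the C4 methyl pseudoaxial and the planar ester pseudoequatorial (least allylic strain against the C3 ethyl group and the metal) leading to 26. Site selectivity among three alkenes is needed and is secured by ring size, since C6=C7 and the side-chain alkene could only give four-membered rings, while the two quaternary carbons of the tether hold alkyne and diene close. Face selectivity at C7a has no stronger guarantee than this conformational preference and is the main uncertainty; base-free conditions are chosen so that C6=C7 does not migrate into conjugation with the new enone.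

Step 14
Reactants: 26 methyl (1S,4S,5S,7aR)-5-[(1E)-3-(tert-butyldimethylsilyloxy)prop-1-en-1-yl]-3,5-diethyl-1,4,7-trimethyl-2-oxo-2,4,5,7a-tetrahydro-1H-indene-4-carboxylate
Product: 27 methyl (1S,2S,4S,5S,7aR)-5-[(1E)-3-(tert-butyldimethylsilyloxy)prop-1-en-1-yl]-3,5-diethyl-2-hydroxy-1,4,7-trimethyl-2,4,5,7a-tetrahydro-1H-indene-4-carboxylate
Conditions: DIBAL-H (1.1 equiv), CH2Cl2, −78 °C; Rochelle salt
Reagents that add atoms: none
Why: 1,2-Reduction of the enone by the bulky aluminium hydride should occur anti to the adjacent C1 methyl group and give the C2 alcohol cis to that methyl, while the ester between two quaternary carbons reacts far more slowly at −78 °C.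

Step 15
Reactants: 27 methyl (1S,2S,4S,5S,7aR)-5-[(1E)-3-(tert-butyldimethylsilyloxy)prop-1-en-1-yl]-3,5-diethyl-2-hydroxy-1,4,7-trimethyl-2,4,5,7a-tetrahydro-1H-indene-4-carboxylate
Product: 28 methyl (1S,2S,4S,5S,7aR)-5-[(1E)-3-(tert-butyldimethylsilyloxy)prop-1-en-1-yl]-3,5-diethyl-2-(formyloxy)-1,4,7-trimethyl-2,4,5,7a-tetrahydro-1H-indene-4-carboxylate
Conditions: AcOCHO, pyridine, CH2Cl2, 0 °C
Reagents that add atoms: acetic formic anhydride, CC(=O)OC=O
Why: The mixed anhydride transfers the small formyl group to the hindered allylic alcohol under basic conditions, with retention at C2 and without ionising the allylic system.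

Step 16
Reactants: 28 methyl (1S,2S,4S,5S,7aR)-5-[(1E)-3-(tert-butyldimethylsilyloxy)prop-1-en-1-yl]-3,5-diethyl-2-(formyloxy)-1,4,7-trimethyl-2,4,5,7a-tetrahydro-1H-indene-4-carboxylate
Product: 29 methyl (1R,3aR,4R,5S,7aS)-5-[(1E)-3-(tert-butyldimethylsilyloxy)prop-1-en-1-yl]-3,5-diethyl-1,4,7-trimethyl-3a,4,5,7a-tetrahydro-1H-indene-4-carboxylate
Conditions: Pd(OAc)2 (5 mol%), n-Bu3P (5 mol%), 1,4-dioxane, 60 °C
Reagents that add atoms: none
Why: In this palladium-catalysed hydrogenolysis of an allylic formate (Tsuji-type reductive transposition), Pd(0) ionises the formate with inversion, decarboxylation gives an allylpalladium hydride, and with n-Bu3P the hydride passes from the metal to the more substituted terminus C3a on the face opposite to the formate and anti to the C4 methyl, which sets the trans ring fusion and moves the double bond to C2=C3, as is established for ring-junction formation in hydrindane allylic formates.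

Step 17
Reactants: 29 methyl (1R,3aR,4R,5S,7aS)-5-[(1E)-3-(tert-butyldimethylsilyloxy)prop-1-en-1-yl]-3,5-diethyl-1,4,7-trimethyl-3a,4,5,7a-tetrahydro-1H-indene-4-carboxylate
Product: 30 methyl (1R,3aR,4R,5S,7aS)-3,5-diethyl-5-[(1E)-3-hydroxyprop-1-en-1-yl]-1,4,7-trimethyl-3a,4,5,7a-tetrahydro-1H-indene-4-carboxylate
Conditions: HF·pyridine, pyridine, THF, 0 °C → rt
Reagents that add atoms: none
Why: Buffered fluoride cleaves the primary silyl ether and leaves the hindered ester and the trisubstituted alkenes unchanged.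

Step 18
Reactants: 30 methyl (1R,3aR,4R,5S,7aS)-3,5-diethyl-5-[(1E)-3-hydroxyprop-1-en-1-yl]-1,4,7-trimethyl-3a,4,5,7a-tetrahydro-1H-indene-4-carboxylate
Product: 31 methyl (1R,3aR,4R,5S,7aS)-3,5-diethyl-1,4,7-trimethyl-5-[(1E)-3-oxoprop-1-en-1-yl]-3a,4,5,7a-tetrahydro-1H-indene-4-carboxylate
Conditions: activated MnO2, CH2Cl2, rt
Reagents that add atoms: none
Why: Manganese dioxide oxidises the allylic alcohol selectively to the (E)-enal, which has no γ-hydrogen and cannot deconjugate.

Step 19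
Reactants: 31 methyl (1R,3aR,4R,5S,7aS)-3,5-diethyl-1,4,7-trimethyl-5-[(1E)-3-oxoprop-1-en-1-yl]-3a,4,5,7a-tetrahydro-1H-indene-4-carboxylate; 32 diethyl benzylphosphonate
Product: 34 methyl (1R,3aR,4R,5S,7aS)-3,5-diethyl-1,4,7-trimethyl-5-[(1E,3E)-4-phenylbuta-1,3-dien-1-yl]-3a,4,5,7a-tetrahydro-1H-indene-4-carboxylate, via sodium phosphonate carbanion 33 (not isolated)
Conditions: NaH, THF, 0 °C; then 31, 0 °C → rt
Reagents that add atoms: none
Why: Horner–Wadsworth–Emmons olefination with a benzylphosphonate anion gives the (E)-styryl double bond, and the substrate has no enolisable position that the base could epimerise.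

Step 20
Reactants: 34 methyl (1R,3aR,4R,5S,7aS)-3,5-diethyl-1,4,7-trimethyl-5-[(1E,3E)-4-phenylbuta-1,3-dien-1-yl]-3a,4,5,7a-tetrahydro-1H-indene-4-carboxylate
Product: 35 (1R,3aR,4R,5S,7aS)-3,5-diethyl-1,4,7-trimethyl-5-[(1E,3E)-4-phenylbuta-1,3-dien-1-yl]-3a,4,5,7a-tetrahydro-1H-indene-4-carboxylic acid
Conditions: NaSEt, DMF, 80 °C; aq. HCl
Reagents that add atoms: none
Why: The thiolate attacks the ester methyl group (SN2 dealkylation), which bypasses the carbonyl shielded by two adjacent quaternary carbons and touches no stereocentre or alkene.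

**Compound list**

1 | but-1-yne | CCC#C | starting material
2 | (tert-butyldimethylsilyloxy)acetaldehyde | O=CCO[Si](C)(C)C(C)(C)C | starting material
3 | but-1-yn-1-yllithium | [Li]C#CCC | intermediate
4 | rac-1-(tert-butyldimethylsilyloxy)hex-3-yn-2-ol | CCC#CC(O)CO[Si](C)(C)C(C)(C)C | intermediate
5 | 1-(tert-butyldimethylsilyloxy)hex-3-yn-2-one | CCC#CC(=O)CO[Si](C)(C)C(C)(C)C | intermediate
6 | (2S)-1-(tert-butyldimethylsilyloxy)hex-3-yn-2-ol | CCC#C[C@H](O)CO[Si](C)(C)C(C)(C)C | intermediate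
7 | sodium (5S)-5-[(tert-butyldimethylsilyloxy)methyl]-3-ethyl-2,2-bis(2-methoxyethoxy)-2,5-dihydro-1,2-oxaaluminol-2-uide (cyclic alkenylalanate) | CCC1=C[C@@H](CO[Si](C)(C)C(C)(C)C)O[Al-]1(OCCOC)OCCOC.[Na+] | intermediate
8 | (2S,3Z)-1-(tert-butyldimethylsilyloxy)-4-iodohex-3-en-2-ol | CC/C(I)=C/[C@H](O)CO[Si](C)(C)C(C)(C)C | intermediate
9 | propyne | CC#C | starting material
10 | bis(pinacolato)diboron | CC1(C)OB(OC1(C)C)B1OC(C)(C)C(C)(C)O1 | starting material
11 | (E)-1,2-bis(4,4,5,5-tetramethyl-1,3,2-dioxaborolan-2-yl)prop-1-ene (boryl groups cis) | C/C(B1OC(C)(C)C(C)(C)O1)=C/B1OC(C)(C)C(C)(C)O1 | intermediate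
12 | (2S,3Z,5E)-1-(tert-butyldimethylsilyloxy)-4-ethyl-6-(4,4,5,5-tetramethyl-1,3,2-dioxaborolan-2-yl)hepta-3,5-dien-2-ol | CC(C)(C)[Si](C)(C)OC[C@@H](O)/C=C(CC)\C=C(\C)B1OC(C)(C)C(C)(C)O1 | intermediate
13 | (E)-1-bromoprop-1-ene | C/C=C/Br | starting material
14 | (2S,3Z,5Z,7E)-1-(tert-butyldimethylsilyloxy)-4-ethyl-6-methylnona-3,5,7-trien-2-ol | CC(C)(C)[Si](C)(C)OC[C@@H](O)/C=C(CC)\C=C(\C)/C=C/C | intermediate
15 | hex-3-yn-1-ol | CCC#CCCO | starting material
16 | hex-3-ynoic acid | CCC#CCC(=O)O | intermediate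
17 | dilithium hex-1-en-3-yne-1,1-diolate (dianion of 16) | CCC#CC=C(O[Li])O[Li] | intermediate
18 | rac-2-methylhex-3-ynoic acid | CCC#CC(C)C(=O)O | intermediate
19 | (2S,3Z,5Z,7E)-1-(tert-butyldimethylsilyloxy)-4-ethyl-6-methylnona-3,5,7-trien-2-yl 2-methylhex-3-ynoate | CCC#CC(C)C(=O)O[C@H](CO[Si](C)(C)C(C)(C)C)/C=C(CC)\C=C(\C)/C=C/C | intermediate
20 | lithium enolate of 19 (butynyl cis to O–Li, methyl cis to the allyloxy group) | CCC#C/C(C)=C(\O[Li])O[C@H](CO[Si](C)(C)C(C)(C)C)/C=C(CC)\C=C(\C)/C=C/C | intermediate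
21 | (Z)-trimethylsilyl ketene acetal of 19 (butynyl cis to OSiMe3) | CCC#C/C(C)=C(\O[Si](C)(C)C)O[C@H](CO[Si](C)(C)C(C)(C)C)/C=C(CC)\C=C(\C)/C=C/C | intermediate
22 | trimethylsilyl (2S,3S,4Z,6E)-2-(but-1-yn-1-yl)-3-[(1E)-3-(tert-butyldimethylsilyloxy)prop-1-en-1-yl]-3-ethyl-2,5-dimethylocta-4,6-dienoate | CCC#C[C@@](C)(C(=O)O[Si](C)(C)C)[C@](/C=C/CO[Si](C)(C)C(C)(C)C)(CC)/C=C(C)\C=C\C | intermediate
23 | (2S,3S,4Z,6E)-2-(but-1-yn-1-yl)-3-[(1E)-3-(tert-butyldimethylsilyloxy)prop-1-en-1-yl]-3-ethyl-2,5-dimethylocta-4,6-dienoic acid | CCC#C[C@@](C)(C(=O)O)[C@](/C=C/CO[Si](C)(C)C(C)(C)C)(CC)/C=C(C)\C=C\C | intermediate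
24 | methyl (2S,3S,4Z,6E)-2-(but-1-yn-1-yl)-3-[(1E)-3-(tert-butyldimethylsilyloxy)prop-1-en-1-yl]-3-ethyl-2,5-dimethylocta-4,6-dienoate | CCC#C[C@@](C)(C(=O)OC)[C@](/C=C/CO[Si](C)(C)C(C)(C)C)(CC)/C=C(C)\C=C\C | intermediate
25 | hexacarbonyldicobalt complex of 24 (alkyne bridging both cobalt atoms) | CCC12[Co]3(=C=O)(=C=O)(=C=O)[Co]1(=C=O)(=C=O)(=C=O)C23[C@@](C)(C(=O)OC)[C@](/C=C/CO[Si](C)(C)C(C)(C)C)(CC)/C=C(C)\C=C\C | intermediate
26 | methyl (1S,4S,5S,7aR)-5-[(1E)-3-(tert-butyldimethylsilyloxy)prop-1-en-1-yl]-3,5-diethyl-1,4,7-trimethyl-2-oxo-2,4,5,7a-tetrahydro-1H-indene-4-carboxylate | CCC1=C2[C@@](C)(C(=O)OC)[C@](/C=C/CO[Si](C)(C)C(C)(C)C)(CC)C=C(C)[C@H]2[C@H](C)C1=O | intermediate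
27 | methyl (1S,2S,4S,5S,7aR)-5-[(1E)-3-(tert-butyldimethylsilyloxy)prop-1-en-1-yl]-3,5-diethyl-2-hydroxy-1,4,7-trimethyl-2,4,5,7a-tetrahydro-1H-indene-4-carboxylate | CCC1=C2[C@@](C)(C(=O)OC)[C@](/C=C/CO[Si](C)(C)C(C)(C)C)(CC)C=C(C)[C@H]2[C@H](C)[C@@H]1O | intermediate
28 | methyl (1S,2S,4S,5S,7aR)-5-[(1E)-3-(tert-butyldimethylsilyloxy)prop-1-en-1-yl]-3,5-diethyl-2-(formyloxy)-1,4,7-trimethyl-2,4,5,7a-tetrahydro-1H-indene-4-carboxylate | CCC1=C2[C@@](C)(C(=O)OC)[C@](/C=C/CO[Si](C)(C)C(C)(C)C)(CC)C=C(C)[C@H]2[C@H](C)[C@@H]1OC=O | intermediate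
29 | methyl (1R,3aR,4R,5S,7aS)-5-[(1E)-3-(tert-butyldimethylsilyloxy)prop-1-en-1-yl]-3,5-diethyl-1,4,7-trimethyl-3a,4,5,7a-tetrahydro-1H-indene-4-carboxylate | CCC1=C[C@@H](C)[C@@H]2C(C)=C[C@@](/C=C/CO[Si](C)(C)C(C)(C)C)(CC)[C@](C)(C(=O)OC)[C@@H]12 | intermediate
30 | methyl (1R,3aR,4R,5S,7aS)-3,5-diethyl-5-[(1E)-3-hydroxyprop-1-en-1-yl]-1,4,7-trimethyl-3a,4,5,7a-tetrahydro-1H-indene-4-carboxylate | CCC1=C[C@@H](C)[C@@H]2C(C)=C[C@@](/C=C/CO)(CC)[C@](C)(C(=O)OC)[C@@H]12 | intermediate
31 | methyl (1R,3aR,4R,5S,7aS)-3,5-diethyl-1,4,7-trimethyl-5-[(1E)-3-oxoprop-1-en-1-yl]-3a,4,5,7a-tetrahydro-1H-indene-4-carboxylate | CCC1=C[C@@H](C)[C@@H]2C(C)=C[C@@](/C=C/C=O)(CC)[C@](C)(C(=O)OC)[C@@H]12 | intermediate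
32 | diethyl benzylphosphonate | CCOP(=O)(Cc1ccccc1)OCC | starting material
33 | sodium salt of the diethyl benzylphosphonate carbanion | [Na+].CCOP(=O)([CH-]c1ccccc1)OCC | intermediate
34 | methyl (1R,3aR,4R,5S,7aS)-3,5-diethyl-1,4,7-trimethyl-5-[(1E,3E)-4-phenylbuta-1,3-dien-1-yl]-3a,4,5,7a-tetrahydro-1H-indene-4-carboxylate | CCC1=C[C@@H](C)[C@@H]2C(C)=C[C@@](/C=C/C=C/c3ccccc3)(CC)[C@](C)(C(=O)OC)[C@@H]12 | intermediate
35 | (1R,3aR,4R,5S,7aS)-3,5-diethyl-1,4,7-trimethyl-5-[(1E,3E)-4-phenylbuta-1,3-dien-1-yl]-3a,4,5,7a-tetrahydro-1H-indene-4-carboxylic acid | CCC1=C[C@@H](C)[C@@H]2C(C)=C[C@@](/C=C/C=C/c3ccccc3)(CC)[C@](C)(C(=O)O)[C@@H]12 | target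

**Count and risks**

Total step count: 20. Longest linear sequence: 17 steps (steps 1–4, 6, 7, 10–20); steps 5, 8 and 9 prepare the side branches.

The three steps most likely to fail:

Step 13. Insertion of the internal, conjugated propenyl alkene into the congested cobalt complex may be slow, so that decomplexation and decomposition of the diene compete; at the temperature then needed the two alkene faces would be discriminated poorly. The fallback sets out from 12 and comes back at 26, and takes the C1 methyl group out of the cyclisation. Suzuki coupling of 12 with vinyl bromide should give the vinyl trienol F1. It is esterified with 18 to the ester F2 and rearranged as in step 11 through the lithium enolate F3, the silyl ketene acetal F4 and the silyl ester F5 to the acid F6. O-Methylation gives the methyl ester F7. Its terminal vinyl group should enter the cobalt-mediated cyclocarbonylation under milder conditions through the cobalt complex F8, giving the enone F9 that lacks the C1 methyl. Kinetic deprotonation at C1 (LDA, THF, −78 °C) gives the lithium enolate F10, and iodomethane should attack it anti to the ring carbon C7 on C7a, which gives 26.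

Step 11. Enolisation may not distinguish methyl from butynyl well enough and give both ketene acetal geometries (hence both C4 epimers), or part of the material may rearrange through a boat. The fallback sets out from 14 and comes back at 24; it fixes the enolate geometry by chelation and builds the alkyne afterwards. Commercial methyl 3-hydroxy-2-methylpropanoate (racemic suffices) is silylated (TESCl, imidazole) to the triethylsilyl ether F11 and saponified to the acid F12. Steglich esterification of 14 gives the ester F13, and PPTS in methanol frees the β-hydroxy ester F14. Two equivalents of LDA give the dilithium alkoxide enolate F15, in which chelation holds CH2O cis to the enolate oxygen and methyl cis to the allyloxy group. Warming takes it through the same chair to the hydroxy acid F16. Methylation (MeI, K2CO3) gives the hydroxy ester F17, Dess–Martin oxidation gives the aldehyde F18, and Colvin homologation with lithiated trimethylsilyldiazomethane gives the terminal alkyne F19. Deprotonation (LiHMDS) to the lithium acetylide F20 and alkylation with ethyl triflate give 24.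

Step 16. The allylpalladium hydride may collapse at C2 (simple deoxygenation to the tetrasubstituted C3=C3a alkene) or lose a β-hydrogen to a cyclopentadiene instead of delivering hydride to the hindered C3a. The fallback sets out from 27 and comes back at 29; it is a reductive 1,3-transposition through an allylic diazene. Mitsunobu displacement of 27 with 2-nitrobenzenesulfonylhydrazide (PPh3, DEAD, N-methylmorpholine, THF, −30 °C) should give, with inversion at C2, the sulfonyl hydrazine F21. On warming it loses 2-nitrobenzenesulfinic acid to give the allylic diazene F22. Its retro-ene loss of dinitrogen transfers hydrogen to C3a on the face of the C2–N bond (anti to the original hydroxyl) and shifts the double bond to C2=C3, which gives 29.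

**Further compounds**

F1 | step 13 | (2S,3Z,5Z)-1-(tert-butyldimethylsilyloxy)-4-ethyl-6-methylocta-3,5,7-trien-2-ol | CC(C)(C)[Si](C)(C)OC[C@@H](O)/C=C(CC)\C=C(\C)C=C
F2 | step 13 | (2S,3Z,5Z)-1-(tert-butyldimethylsilyloxy)-4-ethyl-6-methylocta-3,5,7-trien-2-yl 2-methylhex-3-ynoate | CCC#CC(C)C(=O)O[C@H](CO[Si](C)(C)C(C)(C)C)/C=C(CC)\C=C(\C)C=C
F3 | step 13 | lithium enolate of F2 (butynyl cis to O–Li) | CCC#C/C(C)=C(\O[Li])O[C@H](CO[Si](C)(C)C(C)(C)C)/C=C(CC)\C=C(\C)C=C
F4 | step 13 | (Z)-trimethylsilyl ketene acetal of F2 | CCC#C/C(C)=C(\O[Si](C)(C)C)O[C@H](CO[Si](C)(C)C(C)(C)C)/C=C(CC)\C=C(\C)C=C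
F5 | step 13 | trimethylsilyl (2S,3S,4Z)-2-(but-1-yn-1-yl)-3-[(1E)-3-(tert-butyldimethylsilyloxy)prop-1-en-1-yl]-3-ethyl-2,5-dimethylhepta-4,6-dienoate | CCC#C[C@@](C)(C(=O)O[Si](C)(C)C)[C@](/C=C/CO[Si](C)(C)C(C)(C)C)(CC)/C=C(C)\C=C
F6 | step 13 | (2S,3S,4Z)-2-(but-1-yn-1-yl)-3-[(1E)-3-(tert-butyldimethylsilyloxy)prop-1-en-1-yl]-3-ethyl-2,5-dimethylhepta-4,6-dienoic acid | CCC#C[C@@](C)(C(=O)O)[C@](/C=C/CO[Si](C)(C)C(C)(C)C)(CC)/C=C(C)\C=C
F7 | step 13 | methyl (2S,3S,4Z)-2-(but-1-yn-1-yl)-3-[(1E)-3-(tert-butyldimethylsilyloxy)prop-1-en-1-yl]-3-ethyl-2,5-dimethylhepta-4,6-dienoate | CCC#C[C@@](C)(C(=O)OC)[C@](/C=C/CO[Si](C)(C)C(C)(C)C)(CC)/C=C(C)\C=C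
F8 | step 13 | hexacarbonyldicobalt complex of F7 | CCC12[Co]3(=C=O)(=C=O)(=C=O)[Co]1(=C=O)(=C=O)(=C=O)C23[C@@](C)(C(=O)OC)[C@](/C=C/CO[Si](C)(C)C(C)(C)C)(CC)/C=C(C)\C=C
F9 | step 13 | methyl (4S,5S,7aR)-5-[(1E)-3-(tert-butyldimethylsilyloxy)prop-1-en-1-yl]-3,5-diethyl-4,7-dimethyl-2-oxo-2,4,5,7a-tetrahydro-1H-indene-4-carboxylate | CCC1=C2[C@@](C)(C(=O)OC)[C@](/C=C/CO[Si](C)(C)C(C)(C)C)(CC)C=C(C)[C@H]2CC1=O
F10 | step 13 | lithium enolate of F9 (C1=C2–OLi) | CCC1=C2[C@@](C)(C(=O)OC)[C@](/C=C/CO[Si](C)(C)C(C)(C)C)(CC)C=C(C)[C@H]2C=C1O[Li]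
F11 | step 11 | methyl 2-methyl-3-(triethylsilyloxy)propanoate | CC[Si](CC)(CC)OCC(C)C(=O)OC
F12 | step 11 | 2-methyl-3-(triethylsilyloxy)propanoic acid | CC[Si](CC)(CC)OCC(C)C(=O)O
F13 | step 11 | (2S,3Z,5Z,7E)-1-(tert-butyldimethylsilyloxy)-4-ethyl-6-methylnona-3,5,7-trien-2-yl 2-methyl-3-(triethylsilyloxy)propanoate | CC[Si](CC)(CC)OCC(C)C(=O)O[C@H](CO[Si](C)(C)C(C)(C)C)/C=C(CC)\C=C(\C)/C=C/C
F14 | step 11 | (2S,3Z,5Z,7E)-1-(tert-butyldimethylsilyloxy)-4-ethyl-6-methylnona-3,5,7-trien-2-yl 3-hydroxy-2-methylpropanoate | OCC(C)C(=O)O[C@H](CO[Si](C)(C)C(C)(C)C)/C=C(CC)\C=C(\C)/C=C/C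
F15 | step 11 | dilithium alkoxide enolate of F14 (CH2OLi cis to the enolate O–Li) | [Li]OC/C(C)=C(\O[Li])O[C@H](CO[Si](C)(C)C(C)(C)C)/C=C(CC)\C=C(\C)/C=C/C
F16 | step 11 | (2S,3S,4Z,6E)-3-[(1E)-3-(tert-butyldimethylsilyloxy)prop-1-en-1-yl]-3-ethyl-2-(hydroxymethyl)-2,5-dimethylocta-4,6-dienoic acid | OC[C@@](C)(C(=O)O)[C@](/C=C/CO[Si](C)(C)C(C)(C)C)(CC)/C=C(C)\C=C\C
F17 | step 11 | methyl (2S,3S,4Z,6E)-3-[(1E)-3-(tert-butyldimethylsilyloxy)prop-1-en-1-yl]-3-ethyl-2-(hydroxymethyl)-2,5-dimethylocta-4,6-dienoate | OC[C@@](C)(C(=O)OC)[C@](/C=C/CO[Si](C)(C)C(C)(C)C)(CC)/C=C(C)\C=C\C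
F18 | step 11 | methyl (2S,3S,4Z,6E)-3-[(1E)-3-(tert-butyldimethylsilyloxy)prop-1-en-1-yl]-3-ethyl-2-formyl-2,5-dimethylocta-4,6-dienoate | O=C[C@@](C)(C(=O)OC)[C@](/C=C/CO[Si](C)(C)C(C)(C)C)(CC)/C=C(C)\C=C\C
F19 | step 11 | methyl (2R,3S,4Z,6E)-3-[(1E)-3-(tert-butyldimethylsilyloxy)prop-1-en-1-yl]-3-ethyl-2-ethynyl-2,5-dimethylocta-4,6-dienoate (same spatial arrangement as 24; the C2 descriptor changes only through ligand ranking) | C#C[C@@](C)(C(=O)OC)[C@](/C=C/CO[Si](C)(C)C(C)(C)C)(CC)/C=C(C)\C=C\C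
F20 | step 11 | lithium acetylide of F19 | [Li]C#C[C@@](C)(C(=O)OC)[C@](/C=C/CO[Si](C)(C)C(C)(C)C)(CC)/C=C(C)\C=C\C
F21 | step 16 | methyl (1S,2R,4S,5S,7aR)-5-[(1E)-3-(tert-butyldimethylsilyloxy)prop-1-en-1-yl]-3,5-diethyl-1,4,7-trimethyl-2-[1-(2-nitrobenzenesulfonyl)hydrazin-1-yl]-2,4,5,7a-tetrahydro-1H-indene-4-carboxylate | CCC1=C2[C@@](C)(C(=O)OC)[C@](/C=C/CO[Si](C)(C)C(C)(C)C)(CC)C=C(C)[C@H]2[C@H](C)[C@H]1N(N)S(=O)(=O)c1ccccc1[N+](=O)[O-]
F22 | step 16 | methyl (1S,2R,4S,5S,7aR)-5-[(1E)-3-(tert-butyldimethylsilyloxy)prop-1-en-1-yl]-2-diazenyl-3,5-diethyl-1,4,7-trimethyl-2,4,5,7a-tetrahydro-1H-indene-4-carboxylate | CCC1=C2[C@@](C)(C(=O)OC)[C@](/C=C/CO[Si](C)(C)C(C)(C)C)(CC)C=C(C)[C@H]2[C@H](C)[C@H]1N=N
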